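The ten-membered carbocycle is closed at C9–C10 by reading C10 (tertiary carbinol) and C8 (acyloxy carbon) as an aldol pair. A regiospecific C8 enol silane, unmasked from a β-ketosilane, adds intramolecularly (Mukaiyama aldol) to the C10 methyl ketone, creating the ring and the C10 stereocentre in one operation; C8 is afterwards reduced anti and acylated. The precursor is a trans-α-methylene-γ-butyrolactone (C6, C7, C11, C12) carrying on C7 a (trimethylsilyl)acetyl group and on C6 the Z-C4=C5 chain that ends in the C1/C10 dione, whose C1 carbonyl is held as a 1,3-dithiane. The step exploits the 1,3-dioxygenation C8/C10 and the α-ketol C1/C10; the Z-olefin and lactone preorganise the chain.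

Key step: step 14

Numbering used below (germacrane numbering of the target): C1 ketone carbon, C2 methylene, C3 carbinol, C4=C5 olefin (C15 methyl on C4), C6 lactone O-bearing carbon, C7 ring-fusion carbon, C8 acyloxy carbon, C9 methylene, C10 tertiary carbinol (C14 methyl), C11=C13 exocyclic methylene, C12 lactone carbonyl.

Assumption: in step 4 the ProPhenol antipode that delivers the alkynyl group to the Si face of aldehyde 6 is used (written as the (S,S)-ligand); the route depends on the aldehyde face, not on the ligand label.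

Step 1
Reactants: 1 1,3-dithiane; 2 2-bromo-1,1-diethoxyethane
Product: 3 2-(2,2-diethoxyethyl)-1,3-dithiane
Conditions: n-BuLi, THF, −30 °C; then 2, DMPU, −78 °C to rt
Reagents that add atoms: none
Why: Corey–Seebach alkylation: 2-lithio-1,3-dithiane displaces the primary bromide (SN2) and joins the future C1 (dithiane carbon) to C2–C3 with C3 at the aldehyde level; no stereocentre is formed.

Step 2
Reactants: 3 2-(2,2-diethoxyethyl)-1,3-dithiane; 4 N-methoxy-N-methylacetamide
Product: 5 1-[2-(2,2-diethoxyethyl)-1,3-dithian-2-yl]ethan-1-one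
Conditions: n-BuLi, THF, −20 °C; then 4, −78 to 0 °C; aq. NH4Cl
Reagents that add atoms: none
Why: Second Corey–Seebach metalation and acylation by the N-methoxy-N-methyl amide (the chelated tetrahedral adduct prevents over-addition) gives the C1/C10 dione with C1 masked; the acetal oxygens are γ to the carbanion, so no β-elimination can occur.

Step 3
Reactants: 5 1-[2-(2,2-diethoxyethyl)-1,3-dithian-2-yl]ethan-1-one
Product: 6 2-(2-acetyl-1,3-dithian-2-yl)acetaldehyde
Conditions: 1 M HCl, THF, rt; used crude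
Reagents that add atoms: water, O
Why: Acid-catalysed acetal hydrolysis frees the C3 aldehyde while the dithioacetal, which is stable to aqueous acid, stays intact.

Step 4
Reactants: 6 2-(2-acetyl-1,3-dithian-2-yl)acetaldehyde; 7 methyl propiolate
Product: 8 methyl (4R)-5-(2-acetyl-1,3-dithian-2-yl)-4-hydroxypent-2-ynoate
Conditions: Me2Zn, (S,S)-ProPhenol (20 mol %), Ph3P=O (cat.), toluene, 0 °C
Reagents that add atoms: none
Why: Zinc–ProPhenol catalysed asymmetric alkynylation of an aldehyde: the dinuclear zinc alkynylide adds to the aldehyde in preference to the hindered ketone, and the ligand directs it to the Si face so that C3 is formed as R.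

Step 5
Reactants: 8 methyl (4R)-5-(2-acetyl-1,3-dithian-2-yl)-4-hydroxypent-2-ynoate
Product: 9 methyl (4R)-5-(2-acetyl-1,3-dithian-2-yl)-4-[(tert-butyldimethylsilyl)oxy]pent-2-ynoate
Conditions: TBSCl, imidazole, DMF, rt
Reagents that add atoms: tert-butyldimethylsilyl chloride, CC(C)(C)[Si](C)(C)Cl
Why: Imidazole-mediated silylation of the secondary propargylic alcohol protects O3 for the rest of the route and stops hemiketal formation with the C10 ketone.

Step 6
Reactants: 9 methyl (4R)-5-(2-acetyl-1,3-dithian-2-yl)-4-[(tert-butyldimethylsilyl)oxy]pent-2-ynoate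
Product: 10 methyl (2Z,4R)-5-(2-acetyl-1,3-dithian-2-yl)-4-[(tert-butyldimethylsilyl)oxy]-3-methylpent-2-enoate
Conditions: Me2CuLi (from CuI and 2 MeLi), THF, −78 °C; MeOH then aq. NH4Cl at −78 °C
Reagents that add atoms: lithium dimethylcuprate, [Li+].C[Cu-]C
Why: Conjugate syn-carbocupration of the ynoate and stereoretentive protonation of the alkenylcopper at −78 °C place the C15 methyl on C4 and give the Z-C4=C5 olefin with C3 cis to the ester; the hindered ketone does not react with the cuprate at this temperature.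

Step 7
Reactants: 10 methyl (2Z,4R)-5-(2-acetyl-1,3-dithian-2-yl)-4-[(tert-butyldimethylsilyl)oxy]-3-methylpent-2-enoate
Product: 11 (2Z,4R)-4-[(tert-butyldimethylsilyl)oxy]-5-[2-(1-hydroxyethyl)-1,3-dithian-2-yl]-3-methylpent-2-en-1-ol (both carbinol epimers)
Conditions: DIBAL-H (5 equiv), CH2Cl2, −78 to −20 °C; Rochelle salt
Reagents that add atoms: none
Why: DIBAL-H reduces the enoate in a 1,2-sense to the Z-allylic alcohol and the ketone to the carbinol (both epimers, which converge in step 8); the olefin geometry and C3 are untouched.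

Step 8
Reactants: 11 (2Z,4R)-4-[(tert-butyldimethylsilyl)oxy]-5-[2-(1-hydroxyethyl)-1,3-dithian-2-yl]-3-methylpent-2-en-1-ol
Product: 12 (2Z,4R)-5-(2-acetyl-1,3-dithian-2-yl)-4-[(tert-butyldimethylsilyl)oxy]-3-methylpent-2-enal
Conditions: SO3·pyridine, DMSO, iPr2NEt, CH2Cl2, 0 °C
Reagents that add atoms: none
Why: Parikh–Doering oxidation (activated DMSO, compatible with the dithiane) returns both hydroxyls to carbonyls, giving the Z-enal (C6) and the C10 methyl ketone without olefin isomerisation at 0 °C.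

Step 9
Reactants: 13 dimethyl itaconate
Product: 14 3-(methoxycarbonyl)but-3-enoic acid
Conditions: LiOH·H2O (1.0 equiv), THF/H2O, 0 °C; then 1 M HCl
Reagents that add atoms: lithium hydroxide, [Li+].[OH-]
Why: Regioselective saponification: hydroxide attacks the unhindered saturated ester faster than the conjugated, α-substituted acrylate ester, so one equivalent gives the half acid.

Step 10
Reactants: 14 3-(methoxycarbonyl)but-3-enoic acid; 15 (S)-4-benzyloxazolidin-2-one
Product: 17 methyl 4-[(4S)-4-benzyl-2-oxo-1,3-oxazolidin-3-yl]-2-methylidene-4-oxobutanoate, via acid chloride 16 (not isolated)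
Conditions: (COCl)2, DMF (cat.), CH2Cl2, 0 °C; then 15, n-BuLi, THF, −78 °C
Reagents that add atoms: oxalyl chloride, O=C(Cl)C(=O)Cl (the Cl of 16 only)
Why: N-Acylation of the lithiated oxazolidinone by the acid chloride is the standard preparation of an Evans imide; no amine base is present, so the β,γ-double bond stays in place.

Step 11
Reactants: 17 methyl 4-[(4S)-4-benzyl-2-oxo-1,3-oxazolidin-3-yl]-2-methylidene-4-oxobutanoate; 12 (2Z,4R)-5-(2-acetyl-1,3-dithian-2-yl)-4-[(tert-butyldimethylsilyl)oxy]-3-methylpent-2-enal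
Product: 19 (4S)-4-benzyl-3-{[(2R,3S)-2-{(1Z,3R)-4-(2-acetyl-1,3-dithian-2-yl)-3-[(tert-butyldimethylsilyl)oxy]-2-methylbut-1-en-1-yl}-4-methylidene-5-oxooxolan-3-yl]carbonyl}-1,3-oxazolidin-2-one (trans lactone), via aldol adduct 18 (not isolated)
Conditions: Bu2BOTf, iPr2NEt, CH2Cl2, −78 to 0 °C; then 12, −78 to −20 °C; pH 7 buffer/MeOH (no peroxide); then PPTS (cat.), CH2Cl2, rt
Reagents that add atoms: none
Why: Evans syn aldol: the Z-boron dienolate reacts at its α-carbon (C7) through a Zimmerman–Traxler chair on the enolate face opposite the benzyl group, setting C6 and C7 (aldehyde chosen over the hindered ketone), and the C6 hydroxyl then lactonises onto the acrylate ester to give the trans α-methylene lactone.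

Step 12
Reactants: 19 trans lactone imide
Product: 20 (2R,3S)-2-{(1Z,3R)-4-(2-acetyl-1,3-dithian-2-yl)-3-[(tert-butyldimethylsilyl)oxy]-2-methylbut-1-en-1-yl}-4-methylidene-5-oxooxolane-3-carboxylic acid
Conditions: LiOH, H2O2, THF/H2O, 0 °C, short reaction time; Na2SO3; then pH 3
Reagents that add atoms: lithium hydroperoxide (from LiOH and H2O2), [Li+].[O-]O
Why: Lithium hydroperoxide attacks the exocyclic imide carbonyl selectively (lactone and enoate are spared in a short reaction at 0 °C), releasing the C8 acid and the recoverable auxiliary.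

Step 13
Reactants: 20 lactone acid
Product: 22 (4S,5R)-5-{(1Z,3R)-4-(2-acetyl-1,3-dithian-2-yl)-3-[(tert-butyldimethylsilyl)oxy]-2-methylbut-1-en-1-yl}-3-methylidene-4-[(trimethylsilyl)acetyl]oxolan-2-one, via acid chloride 21 (not isolated)
Conditions: 1-chloro-N,N,2-trimethylprop-1-en-1-amine, CH2Cl2, 0 °C; then Me3SiCH2MgCl (1.05 equiv), CuI (10 mol %), THF, −78 °C
Reagents that add atoms: 1-chloro-N,N,2-trimethylprop-1-en-1-amine, CC(C)=C(Cl)N(C)C (the Cl of 21 only); (trimethylsilyl)methylmagnesium chloride, C[Si](C)(C)C[Mg]Cl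
Why: Neutral acid chloride formation followed by copper-catalysed acylation of the Grignard reagent (a known route to β-ketosilanes) places silicon on C9; the acid chloride is far more electrophilic than the ketone, lactone and enoate at −78 °C.

Step 14
Reactants: 22 β-ketosilane
Product: 24 (3R,6R,7S,10R)-3-[(tert-butyldimethylsilyl)oxy]-10-hydroxy-8-oxo-1,1-(propane-1,3-diyldisulfanediyl)germacra-4Z,11(13)-dien-12,6-olide (target numbering; C1 is a spiro-1,3-dithiane), via enol silane 23 (not isolated)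
Conditions: TMSOTf (5 mol %), CH2Cl2, 0 °C; then slow addition to TiCl4 (2 equiv), CH2Cl2, −78 °C, about 1 mM; aq. NaHCO3
Reagents that add atoms: none
Why: Catalytic TMSOTf induces the 1,3 C-to-O silyl shift of the β-ketosilane, which gives the terminal C8 enol silane 23 regiospecifically (no C7 or C14 enol); TiCl4 then binds the C10 acetyl carbonyl (supported by a dithiane sulfur) and C9 adds to C10 with loss of Me3SiCl, directly or through the trichlorotitanium enolate. The closest known reaction type is the intramolecular Mukaiyama aldol addition of a silyl enol ether to a ketone, which has been used to close medium carbocycles. The ten-membered carbocycle closes in a 10-(enolendo)-exo-trig mode under high dilution; the competing attack of C9 on C13 of the methylene lactone would be a 5-endo-trig closure and is disfavoured. The new stereocentre C10 is set by the conformation of the forming ring: the Z-C4=C5 bond and the trans-fused lactone restrict the chain so that the acetyl methyl is expected to point to the periphery and C9 to reach the Re face of C10=O, which gives 10R; this is a model, not a secured outcome. The step needs chemoselectivity for C10 over C1 and regiospecific use of C9; the dithiane at C1 removes the second carbonyl and activates C10 inductively, and the silicon placed on C9 in step 13 fixes the nucleophilic carbon. The titanium aldolate resists retro-aldol cleavage until the buffered work-up.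

Step 15
Reactants: 24 macrocyclic ketol
Product: 25 (3R,6R,7R,8R,10R)-3-[(tert-butyldimethylsilyl)oxy]-8,10-dihydroxy-1,1-(propane-1,3-diyldisulfanediyl)germacra-4Z,11(13)-dien-12,6-olide
Conditions: Me4NBH(OAc)3, MeCN/AcOH (1:1), −30 °C
Reagents that add atoms: none
Why: Evans–Saksena reduction: the reagent exchanges an acetate for the C10 hydroxyl and delivers hydride intramolecularly to C8 through a chair transition state, which should give the 1,3-anti diol (8R); lactone and dithiane are inert to this reagent.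

Step 16
Reactants: 25 anti diol
Product: 26 (3R,6R,7R,8R,10R)-3-[(tert-butyldimethylsilyl)oxy]-10-hydroxy-8-[(3-methylbutanoyl)oxy]-1,1-(propane-1,3-diyldisulfanediyl)germacra-4Z,11(13)-dien-12,6-olide
Conditions: 3-methylbutanoic anhydride, Et3N, DMAP (cat.), CH2Cl2, 0 °C
Reagents that add atoms: 3-methylbutanoic anhydride, CC(C)CC(=O)OC(=O)CC(C)C
Why: DMAP-catalysed acyl transfer is selective for the secondary C8 hydroxyl because the tertiary C10 hydroxyl is too hindered.

Step 17
Reactants: 26 isovalerate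
Product: 27 (3R,6R,7R,8R,10R)-3-[(tert-butyldimethylsilyl)oxy]-10-hydroxy-8-[(3-methylbutanoyl)oxy]-1-oxogermacra-4Z,11(13)-dien-12,6-olide
Conditions: PhI(OCOCF3)2, MeCN/H2O (9:1), NaHCO3, 0 °C
Reagents that add atoms: water, O
Why: Oxidative dithioacetal hydrolysis with an iodine(III) reagent (S-activation, ring opening, hydrolysis) unmasks the C1 ketone, and the liberated dithiol is oxidised so that it cannot add to the methylene lactone.

Step 18
Reactants: 27 silyl ether of the target
Product: 28 target, (3R,6R,7R,8R,10R)-3,10-dihydroxy-8-[(3-methylbutanoyl)oxy]-1-oxogermacra-4Z,11(13)-dien-12,6-olide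
Conditions: HF·pyridine, THF/pyridine, 0 °C to rt
Reagents that add atoms: none
Why: Fluoride-mediated desilylation under buffered, non-basic conditions frees the C3 hydroxyl without retro-aldol cleavage or β-elimination of the β-hydroxy ketone.

Compound list
1 | 1,3-dithiane | C1CSCSC1 | starting material
2 | 2-bromo-1,1-diethoxyethane | CCOC(CBr)OCC | starting material
3 | 2-(2,2-diethoxyethyl)-1,3-dithiane | CCOC(CC1SCCCS1)OCC | intermediate
4 | N-methoxy-N-methylacetamide | CC(=O)N(C)OC | starting material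
5 | 1-[2-(2,2-diethoxyethyl)-1,3-dithian-2-yl]ethan-1-one | CCOC(CC1(C(C)=O)SCCCS1)OCC | intermediate
6 | 2-(2-acetyl-1,3-dithian-2-yl)acetaldehyde | CC(=O)C1(CC=O)SCCCS1 | intermediate
7 | methyl propiolate | C#CC(=O)OC | starting material
8 | methyl (4R)-5-(2-acetyl-1,3-dithian-2-yl)-4-hydroxypent-2-ynoate | CC(=O)C1(C[C@@H](O)C#CC(=O)OC)SCCCS1 | intermediate
9 | methyl (4R)-5-(2-acetyl-1,3-dithian-2-yl)-4-[(tert-butyldimethylsilyl)oxy]pent-2-ynoate | CC(=O)C1(C[C@@H](O[Si](C)(C)C(C)(C)C)C#CC(=O)OC)SCCCS1 | intermediate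
10 | methyl (2Z,4R)-5-(2-acetyl-1,3-dithian-2-yl)-4-[(tert-butyldimethylsilyl)oxy]-3-methylpent-2-enoate | CC(=O)C1(C[C@@H](O[Si](C)(C)C(C)(C)C)/C(C)=C\C(=O)OC)SCCCS1 | intermediate
11 | (2Z,4R)-4-[(tert-butyldimethylsilyl)oxy]-5-[2-(1-hydroxyethyl)-1,3-dithian-2-yl]-3-methylpent-2-en-1-ol (carbinol epimers) | CC(O)C1(C[C@@H](O[Si](C)(C)C(C)(C)C)/C(C)=C\CO)SCCCS1 | intermediate
12 | (2Z,4R)-5-(2-acetyl-1,3-dithian-2-yl)-4-[(tert-butyldimethylsilyl)oxy]-3-methylpent-2-enal | CC(=O)C1(C[C@@H](O[Si](C)(C)C(C)(C)C)/C(C)=C\C=O)SCCCS1 | intermediate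
13 | dimethyl itaconate | C=C(CC(=O)OC)C(=O)OC | starting material
14 | 3-(methoxycarbonyl)but-3-enoic acid | C=C(CC(=O)O)C(=O)OC | intermediate
15 | (S)-4-benzyloxazolidin-2-one | O=C1OC[C@H](Cc2ccccc2)N1 | starting material
16 | methyl 4-chloro-2-methylidene-4-oxobutanoate | C=C(CC(=O)Cl)C(=O)OC | intermediate (not isolated)
17 | methyl 4-[(4S)-4-benzyl-2-oxo-1,3-oxazolidin-3-yl]-2-methylidene-4-oxobutanoate | C=C(CC(=O)N1[C@@H](Cc2ccccc2)COC1=O)C(=O)OC | intermediate
18 | methyl (3S,4R,5Z,7R)-8-(2-acetyl-1,3-dithian-2-yl)-3-{[(4S)-4-benzyl-2-oxo-1,3-oxazolidin-3-yl]carbonyl}-7-[(tert-butyldimethylsilyl)oxy]-4-hydroxy-6-methyl-2-methylideneoct-5-enoate (syn aldol adduct) | COC(=O)C(=C)[C@@H]([C@H](O)/C=C(/C)[C@H](O[Si](C)(C)C(C)(C)C)CC1(SCCCS1)C(C)=O)C(=O)N1[C@@H](Cc2ccccc2)COC1=O | intermediate (not isolated)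
19 | (4S)-4-benzyl-3-{[(2R,3S)-2-{(1Z,3R)-4-(2-acetyl-1,3-dithian-2-yl)-3-[(tert-butyldimethylsilyl)oxy]-2-methylbut-1-en-1-yl}-4-methylidene-5-oxooxolan-3-yl]carbonyl}-1,3-oxazolidin-2-one | C=C1C(=O)O[C@H](/C=C(/C)[C@H](O[Si](C)(C)C(C)(C)C)CC2(SCCCS2)C(C)=O)[C@H]1C(=O)N1[C@@H](Cc2ccccc2)COC1=O | intermediate
20 | (2R,3S)-2-{(1Z,3R)-4-(2-acetyl-1,3-dithian-2-yl)-3-[(tert-butyldimethylsilyl)oxy]-2-methylbut-1-en-1-yl}-4-methylidene-5-oxooxolane-3-carboxylic acid | C=C1C(=O)O[C@H](/C=C(/C)[C@H](O[Si](C)(C)C(C)(C)C)CC2(SCCCS2)C(C)=O)[C@H]1C(=O)O | intermediate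
21 | (2R,3S)-2-{(1Z,3R)-4-(2-acetyl-1,3-dithian-2-yl)-3-[(tert-butyldimethylsilyl)oxy]-2-methylbut-1-en-1-yl}-4-methylidene-5-oxooxolane-3-carbonyl chloride | C=C1C(=O)O[C@H](/C=C(/C)[C@H](O[Si](C)(C)C(C)(C)C)CC2(SCCCS2)C(C)=O)[C@H]1C(=O)Cl | intermediate (not isolated)
22 | (4S,5R)-5-{(1Z,3R)-4-(2-acetyl-1,3-dithian-2-yl)-3-[(tert-butyldimethylsilyl)oxy]-2-methylbut-1-en-1-yl}-3-methylidene-4-[(trimethylsilyl)acetyl]oxolan-2-one | C=C1C(=O)O[C@H](/C=C(/C)[C@H](O[Si](C)(C)C(C)(C)C)CC2(SCCCS2)C(C)=O)[C@H]1C(=O)C[Si](C)(C)C | intermediate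
23 | (4S,5R)-5-{(1Z,3R)-4-(2-acetyl-1,3-dithian-2-yl)-3-[(tert-butyldimethylsilyl)oxy]-2-methylbut-1-en-1-yl}-3-methylidene-4-{1-[(trimethylsilyl)oxy]ethenyl}oxolan-2-one | C=C1C(=O)O[C@H](/C=C(/C)[C@H](O[Si](C)(C)C(C)(C)C)CC2(SCCCS2)C(C)=O)[C@H]1C(=C)O[Si](C)(C)C | intermediate (not isolated)
24 | (3R,6R,7S,10R)-3-[(tert-butyldimethylsilyl)oxy]-10-hydroxy-8-oxo-1,1-(propane-1,3-diyldisulfanediyl)germacra-4Z,11(13)-dien-12,6-olide | C=C1C(=O)O[C@@H]2/C=C(/C)[C@H](O[Si](C)(C)C(C)(C)C)CC3(SCCCS3)[C@](C)(O)CC(=O)[C@@H]12 | intermediate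
25 | (3R,6R,7R,8R,10R)-3-[(tert-butyldimethylsilyl)oxy]-8,10-dihydroxy-1,1-(propane-1,3-diyldisulfanediyl)germacra-4Z,11(13)-dien-12,6-olide | C=C1C(=O)O[C@@H]2/C=C(/C)[C@H](O[Si](C)(C)C(C)(C)C)CC3(SCCCS3)[C@](C)(O)C[C@@H](O)[C@@H]12 | intermediate
26 | (3R,6R,7R,8R,10R)-3-[(tert-butyldimethylsilyl)oxy]-10-hydroxy-8-[(3-methylbutanoyl)oxy]-1,1-(propane-1,3-diyldisulfanediyl)germacra-4Z,11(13)-dien-12,6-olide | C=C1C(=O)O[C@@H]2/C=C(/C)[C@H](O[Si](C)(C)C(C)(C)C)CC3(SCCCS3)[C@](C)(O)C[C@@H](OC(=O)CC(C)C)[C@@H]12 | intermediate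
27 | (3R,6R,7R,8R,10R)-3-[(tert-butyldimethylsilyl)oxy]-10-hydroxy-8-[(3-methylbutanoyl)oxy]-1-oxogermacra-4Z,11(13)-dien-12,6-olide | C=C1C(=O)O[C@@H]2/C=C(/C)[C@H](O[Si](C)(C)C(C)(C)C)CC(=O)[C@](C)(O)C[C@@H](OC(=O)CC(C)C)[C@@H]12 | intermediate
28 | (3R,6R,7R,8R,10R)-3,10-dihydroxy-8-[(3-methylbutanoyl)oxy]-1-oxogermacra-4Z,11(13)-dien-12,6-olide (CNP0406522.1) | C=C1C(=O)O[C@@H]2/C=C(/C)[C@H](O)CC(=O)[C@](C)(O)C[C@@H](OC(=O)CC(C)C)[C@@H]12 | target

Total step count: 18
Longest linear sequence: 16 steps (steps 1–8, then 11–18, from 1,3-dithiane)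

Steps most likely to fail

1. Step 14 (key ring closure). Oligomerisation may outrun closure of the strained ten-membered ring, the enol silane may be protodesilylated to the methyl ketone before it adds, and C9 may attack the wrong face of the C10 carbonyl, giving the C10 epimer. The fallback forms the same bond from a reductively generated, metal-chelated enolate. It sets out from acid 20 and rejoins the route at 24, so it also bypasses step 13. Acid 20 is converted into acid chloride 21 as in step 13 and treated with (trimethylsilyl)diazomethane (CaO, MeCN/THF, 0 °C), which should give the diazomethyl ketone F1. Acylation is expected to be faster than dipolar cycloaddition of this hindered diazoalkane to the methylene lactone. Brief treatment with 48 % HBr in Et2O at −20 °C should give the bromomethyl ketone F2. Slow addition of F2 to SmI2 (2.2 equiv) in THF at −78 °C under high dilution should generate the samarium(III) enolate at C9 and close the ring by an intramolecular Reformatsky-type aldol addition to the C10 ketone through a chelated, closed transition state, giving 24.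

2. Step 11 (dienolate aldol). The boron dienolate may react at its γ-carbon (C13), the exocyclic double bond may migrate into conjugation (C7=C11), or C7 may epimerise under the amine base. The fallback introduces the methylene after the aldol; it sets out from 12 and rejoins at 20. The saturated succinyl imide F3 (from methyl 4-chloro-4-oxobutanoate and lithiated 15) is enolised with Bu2BOTf/iPr2NEt and added to 12, which should give the syn aldol adduct F4. PPTS should lactonise F4 to the saturated trans lactone imide F5, and LiOH/H2O2 should then give the lactone acid F6. Methyl magnesium carbonate (DMF, 125 °C) should carboxylate C11 to the α-carboxy lactone F7; carboxylation of the C10 methyl ketone is reversible and should revert on acidification and gentle warming. Aqueous formaldehyde with N-methylaniline in AcOH/NaOAc should then effect decarboxylative Mannich methylenation to 20.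

3. Step 15 (directed reduction). Exchange of the hindered tertiary C10 hydroxyl onto boron may be slow, and the ring conformation may override the chair transition state so that hydride reaches the wrong face of C8. The fallback aims for the opposite diol on purpose and corrects C8 during esterification; it sets out from 24 and rejoins at 26. Chelation-controlled Narasaka–Prasad reduction (Et2BOMe, NaBH4, THF/MeOH, −78 °C) should give the syn diol F8 (8S). Mitsunobu esterification of F8 with 3-methylbutanoic acid (PPh3, DIAD, toluene, 0 °C) should then acylate the secondary hydroxyl with inversion at C8 and give 26 directly.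

Further compounds
F1 | step 14 | (4S,5R)-5-{(1Z,3R)-4-(2-acetyl-1,3-dithian-2-yl)-3-[(tert-butyldimethylsilyl)oxy]-2-methylbut-1-en-1-yl}-4-(diazoacetyl)-3-methylideneoxolan-2-one | C=C1C(=O)O[C@H](/C=C(/C)[C@H](O[Si](C)(C)C(C)(C)C)CC2(SCCCS2)C(C)=O)[C@H]1C(=O)C=[N+]=[N-]
F2 | step 14 | (4S,5R)-5-{(1Z,3R)-4-(2-acetyl-1,3-dithian-2-yl)-3-[(tert-butyldimethylsilyl)oxy]-2-methylbut-1-en-1-yl}-4-(bromoacetyl)-3-methylideneoxolan-2-one | C=C1C(=O)O[C@H](/C=C(/C)[C@H](O[Si](C)(C)C(C)(C)C)CC2(SCCCS2)C(C)=O)[C@H]1C(=O)CBr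
F3 | step 11 | methyl 4-[(4S)-4-benzyl-2-oxo-1,3-oxazolidin-3-yl]-4-oxobutanoate | COC(=O)CCC(=O)N1[C@@H](Cc2ccccc2)COC1=O
F4 | step 11 | methyl (3S,4R,5Z,7R)-8-(2-acetyl-1,3-dithian-2-yl)-3-{[(4S)-4-benzyl-2-oxo-1,3-oxazolidin-3-yl]carbonyl}-7-[(tert-butyldimethylsilyl)oxy]-4-hydroxy-6-methyloct-5-enoate | COC(=O)C[C@@H]([C@H](O)/C=C(/C)[C@H](O[Si](C)(C)C(C)(C)C)CC1(SCCCS1)C(C)=O)C(=O)N1[C@@H](Cc2ccccc2)COC1=O
F5 | step 11 | (4S)-4-benzyl-3-{[(2R,3S)-2-{(1Z,3R)-4-(2-acetyl-1,3-dithian-2-yl)-3-[(tert-butyldimethylsilyl)oxy]-2-methylbut-1-en-1-yl}-5-oxooxolan-3-yl]carbonyl}-1,3-oxazolidin-2-one | C1C(=O)O[C@H](/C=C(/C)[C@H](O[Si](C)(C)C(C)(C)C)CC2(SCCCS2)C(C)=O)[C@H]1C(=O)N1[C@@H](Cc2ccccc2)COC1=O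
F6 | step 11 | (2R,3S)-2-{(1Z,3R)-4-(2-acetyl-1,3-dithian-2-yl)-3-[(tert-butyldimethylsilyl)oxy]-2-methylbut-1-en-1-yl}-5-oxooxolane-3-carboxylic acid | C1C(=O)O[C@H](/C=C(/C)[C@H](O[Si](C)(C)C(C)(C)C)CC2(SCCCS2)C(C)=O)[C@H]1C(=O)O
F7 | step 11 | (2R,3S)-2-{(1Z,3R)-4-(2-acetyl-1,3-dithian-2-yl)-3-[(tert-butyldimethylsilyl)oxy]-2-methylbut-1-en-1-yl}-5-oxooxolane-3,4-dicarboxylic acid (C11 epimers) | OC(=O)C1C(=O)O[C@H](/C=C(/C)[C@H](O[Si](C)(C)C(C)(C)C)CC2(SCCCS2)C(C)=O)[C@H]1C(=O)O
F8 | step 15 | (3R,6R,7R,8S,10R)-3-[(tert-butyldimethylsilyl)oxy]-8,10-dihydroxy-1,1-(propane-1,3-diyldisulfanediyl)germacra-4Z,11(13)-dien-12,6-olide | C=C1C(=O)O[C@@H]2/C=C(/C)[C@H](O[Si](C)(C)C(C)(C)C)CC3(SCCCS3)[C@](C)(O)C[C@H](O)[C@@H]12
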